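The target comes out of the catalyst intermediate, one molecule per turnover of the second catalyst, so we ask how many open intermediates those turnovers catch before they fall to side product.

    reagent + catalyst intermediate → second catalyst + target (k1 = 27000 L mol⁻¹ s⁻¹, Ea1 = 11.0 kJ mol⁻¹)
    second catalyst + open intermediate ⇌ catalyst intermediate (K2 = 1100 L mol⁻¹, k2 = 93000 L mol⁻¹ s⁻¹, Ea2 = 12.0 kJ mol⁻¹, ΔH2 = −12.0 kJ mol⁻¹)
    starting material + free catalyst ⇌ free catalyst + open intermediate (K3 = 1.7, k3 = 98000 L mol⁻¹ s⁻¹, Ea3 = 23.0 kJ mol⁻¹, ΔH3 = 12.0 kJ mol⁻¹)
    open intermediate → side product (k4 = 0.044 s⁻¹, Ea4 = 93.0 kJ mol⁻¹)
    (constants at 80 °C)

common to all: free catalyst 1.8 µM; second catalyst 2.0 µM; time 2.0 min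
- green: starting material 0.0010 M; reagent 2.00 mM; temperature 80 °C; everything together at the start
- blue: starting material 0.0010 M (in portions, 2, over 80 s); reagent 2.00 mM; temperature 80 °C; first portion at the start, last at 80 s
- amber: starting material 0.0010 M; reagent 2.00 mM (fed, over 80 s); temperature 80 °C; all else is in the flask from the start; the feed brings no volume worth counting
- red: starting material 0.0010 M (fed, over 8.0 s); reagent 2.00 mM; temperature 80 °C; all else is in the flask from the start; the feed brings no volume worth counting
- grey: starting material 0.0010 M (fed, over 80 s); reagent 2.00 mM; the addition at 40 °C, then warmed to 80 °C; the feed brings no volume worth counting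

- the flask with the highest share of target in target plus side product ("all alike" if they lie within 1.5 percentage points) (green / blue / amber / red / grey / all alike)
- share of target in target plus side product at the end, green
- share of target in target plus side product at the end, blue
- share of target in target plus side product at the end, amber
- share of target in target plus side product at the end, red
- share of target in target plus side product at the end, grey

- at 80 °C the constants are as listed, elsewhere as the activation energies and enthalpies make them

**Step one.** An open intermediate leaves for good in two ways: to side product, at 0.044 s⁻¹, or by capture. Returning to starting material brings the same molecule back to the same choice, so the share of target is the capture constant divided by the sum of the capture constant and that loss constant.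

**Step two.** The second catalyst takes up an open intermediate at 0.186 s⁻¹ in green. The catalyst intermediate then goes on to target at 54.0 s⁻¹, which is the rate constant of that step times [reagent], or falls back at 84.5 s⁻¹. The capture constant, the pseudo-first-order rate at which one open intermediate becomes target, is the uptake times the fraction that goes on: 0.0725 s⁻¹. That gives a first share of 62.2 % for green.

**Step three.** That share means about 311 turnovers per second catalyst and costs reagent, so we take [reagent] midway through the conversion, 1.69 mM. The capture constant falls to 0.0652 s⁻¹ and the share to 59.7 %.

**Step four.** The weak link is the assumption that the second catalyst stands free. Uptake and release balance at a half-saturation level (the Michaelis constant) of 1.40 mM of open intermediate. In green the whole charge opens at once, and equilibrium would put 63.0 % of it in the open form. The pool drains meanwhile, and a molecule meets a level below the peak, so we guess by dividing that amount by 3, which gives 0.210 mM. Capture shrinks by the factor 0.870 to 0.0567 s⁻¹.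

**Step five.** We commit to 56.3 % for green.

The forecast gave 56 % for green, 58 % for blue, 31 % for amber, 56.5 % for red and 74 % for grey, with grey highest, holding that “dosing only slightly eases saturation of the second catalyst”.

The simulation gives 56.3 %, 57.9 %, 32.4 %, 56.5 % and 75.1 % in that order, so grey stands highest. Green ends with 71.9 % of its reagent, which is 281 turnovers per second catalyst. Now take blue's first portion, with mean [reagent] 1.85 mM and open intermediate 0.105 mM. The capture constant becomes 0.0645 s⁻¹, a share of 59.4 %. At 1.33 min, blue holds 29.3 % target and 20.1 % side product, a share of 59.3 %.

(The numbers are those of an exercise.)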